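**Plan**

1. Retrosynthetic cuts, in order: (a) the two MOM ethers; (b) the C3 configuration, back to the racemic ketone; (c) ring C at O1–C2 and C4–C4a in one operation, back to an aryl 2-arylacrylate with O1 held on C4 as an ester and Br on C4a; (d) the ester, to a bromophenol and a 2-arylacrylic acid; (e) the C6–geranyl bond, back to 4,6-dibromoresorcinol.
2. Forward: ring A is dressed first (one C–Br of the symmetrical dibromide takes the geranyl chain at C6, the other stays at C4a), ring B arrives as the acrylic acid, the ester joins them, and ring C closes last in the key step.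
3. Enabling feature: in ring C the carbonyl carbon C4 is bonded to C4a, ortho to the ring-A oxygen O1, and C2 is an unsubstituted CH2 β to C4. An O1–C4 ester is therefore one 1,3-acyl shift from the ketone, after which the freed O1 can add to C2. C3 carries only ring B, so the acrylate has no α-hydrogen.
4. Stereochemistry: C3 (S) is benzylic and α to C4=O, hence labile. It is left racemic in the key step and set in step 10 by dynamic kinetic resolution with RuCl[(S,S)-TsDPEN](p-cymene), then kept through a non-basic oxidation and a low-temperature deprotection. The E alkene comes from geranyl bromide.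

Key step: step 9

Assumption: C3 of the target is S (CIP order C4 > C2 > C1′ > H), and 1, 4 and 8 are purchasable.
Abbreviations: geranyl = (2E)-3,7-dimethylocta-2,6-dien-1-yl; TIPS = triisopropylsilyl; MOM = methoxymethyl; TsDPEN = N-tosyl-1,2-diphenylethane-1,2-diamine; DIC = N,N′-diisopropylcarbodiimide.

**Step 1**
Reactants: 1 4,6-dibromoresorcinol (4,6-dibromobenzene-1,3-diol)
Product: 2 2,4-dibromo-5-(triisopropylsilyloxy)phenol
Conditions: 1 (2 equiv), TIPSCl (1 equiv), imidazole, DMF, 0 °C to rt; excess 1 recovered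
Reagents that add atoms: chlorotriisopropylsilane (TIPSCl), CC(C)[Si](Cl)(C(C)C)C(C)C
Why: The two hydroxyls of the twofold-symmetric diol are equivalent, so silyl ether formation with the diol in excess should give a single mono-ether and marks the oxygen that becomes O1.

**Step 2**
Reactants: 2 2,4-dibromo-5-(triisopropylsilyloxy)phenol
Product: 3 [2,4-dibromo-5-(methoxymethoxy)phenoxy]triisopropylsilane
Conditions: MOMCl, i-Pr2NEt, CH2Cl2, 0 °C to rt
Reagents that add atoms: chloromethyl methyl ether (MOMCl), COCCl
Why: Standard O-alkylation of the remaining phenol gives the MOM acetal, which carries the future 7-oxygen and can chelate lithium in the next step.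

**Step 3**
Reactants: 3 [2,4-dibromo-5-(methoxymethoxy)phenoxy]triisopropylsilane; 4 geranyl bromide [(2E)-1-bromo-3,7-dimethylocta-2,6-diene]
Product: 6 [2-bromo-4-geranyl-5-(methoxymethoxy)phenoxy]triisopropylsilane, via aryllithium 5 (not isolated)
Conditions: n-BuLi (1.0 equiv), THF, −78 °C; then CuI (10 mol %), 4, −78 to −20 °C
Reagents that add atoms: none
Why: Bromine–lithium exchange is expected at the bromide next to the chelating OMOM group and not at the one shielded by the bulky, non-coordinating OTIPS group, and CuI-catalysed SN2 allylation of the aryllithium with the primary allylic bromide should give the linear geranyl arene with the E geometry kept.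

**Step 4**
Reactants: 6 [2-bromo-4-geranyl-5-(methoxymethoxy)phenoxy]triisopropylsilane
Product: 7 2-bromo-4-geranyl-5-(methoxymethoxy)phenol
Conditions: n-Bu4NF (1.1 equiv), AcOH (1.1 equiv), THF, 0 °C
Reagents that add atoms: none
Why: Buffered fluoride cleavage of the aryl silyl ether should free the phenol ortho to bromine while the MOM acetal and the diene survive.

**Step 5**
Reactants: 8 1-(4-hydroxy-2-methoxyphenyl)ethan-1-one
Product: 9 1-[2-methoxy-4-(methoxymethoxy)phenyl]ethan-1-one
Conditions: MOMCl, i-Pr2NEt, CH2Cl2, 0 °C to rt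
Reagents that add atoms: chloromethyl methyl ether (MOMCl), COCCl
Why: Standard MOM protection of the phenol gives a group that tolerates the strong base, palladium and organolithium steps ahead.

**Step 6**
Reactants: 9 1-[2-methoxy-4-(methoxymethoxy)phenyl]ethan-1-one
Product: 11 1-[2-methoxy-4-(methoxymethoxy)phenyl]ethenyl trifluoromethanesulfonate, via potassium enolate 10 (not isolated)
Conditions: KN(SiMe3)2, THF, −78 °C; then PhNTf2, −78 to 0 °C
Reagents that add atoms: N-phenylbis(trifluoromethanesulfonimide) (PhNTf2), O=S(=O)(N(c1ccccc1)S(=O)(=O)C(F)(F)F)C(F)(F)F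
Why: Enol triflate formation by deprotonation of the methyl ketone and O-sulfonylation of the enolate; only one enolate is possible.

**Step 7**
Reactants: 11 1-[2-methoxy-4-(methoxymethoxy)phenyl]ethenyl trifluoromethanesulfonate
Product: 12 2-[2-methoxy-4-(methoxymethoxy)phenyl]prop-2-enoic acid
Conditions: Pd(OAc)2 (5 mol %), PPh3 (10 mol %), CO (1 atm), KOAc, DMF/H2O (9:1), rt
Reagents that add atoms: carbon monoxide, [C-]#[O+]; water, O
Why: Pd(OAc)2/PPh3-catalysed hydroxycarbonylation of the enol triflate (oxidative addition, CO insertion, capture of the acylpalladium by water) should give the 2-arylacrylic acid that holds all three carbons of the future C2–C3–C4 unit.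

**Step 8**
Reactants: 7 2-bromo-4-geranyl-5-(methoxymethoxy)phenol; 12 2-[2-methoxy-4-(methoxymethoxy)phenyl]prop-2-enoic acid
Product: 13 2-bromo-4-geranyl-5-(methoxymethoxy)phenyl 2-[2-methoxy-4-(methoxymethoxy)phenyl]prop-2-enoate
Conditions: DIC, DMAP (10 mol %), CH2Cl2, 0 °C to rt
Reagents that add atoms: none
Why: Steglich esterification joins the two fragments through O1–C4, the temporary bond that places the acyl carbon one 1,3-shift away from C4a.

**Step 9**
Reactants: 13 2-bromo-4-geranyl-5-(methoxymethoxy)phenyl 2-[2-methoxy-4-(methoxymethoxy)phenyl]prop-2-enoate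
Product: 16 rac-6-geranyl-3-[2-methoxy-4-(methoxymethoxy)phenyl]-7-(methoxymethoxy)-2,3-dihydro-4H-chromen-4-one, via aryllithium 14 (not isolated), via 2-hydroxyaryl vinyl ketone 15 (not isolated)
Conditions: t-BuLi (2.0 equiv), THF/Et2O/pentane (4:1:1), −100 °C, 10 min; then AcOH (1.0 equiv), −100 °C to rt; then Et3N (20 mol %), MeOH, rt
Reagents that add atoms: none
Why: Proposed new method: bromine–lithium exchange at C4a gives aryllithium 14, whose carbanion sits next to the ester carbonyl and should attack it through a four-membered tetrahedral alkoxide that collapses to the lithium phenoxide of ketone 15 (anionic ortho-Fries 1,3-O→C acyl shift, forming C4–C4a); after protonation the O1 phenol adds under mild base to the unsubstituted CH2 terminus of the aryl vinyl ketone (oxa-Michael, forming O1–C2) and the enol tautomerises to 16. The closest known reaction types are the halogen–metal-exchange-triggered anionic Fries rearrangement of 2-haloaryl esters and the base-induced cyclisation of 2′-hydroxy-α-methylenedeoxybenzoins to isoflavanones; their union on an aryl 2-arylacrylate is not established. Ring C closes in a 6-endo-trig mode. The new stereocentre C3 arises by protonation of an achiral enol without control and is racemic here; it is set in step 10. The step needs exchange to outrun addition of t-BuLi to the acrylate, and acyl transfer to outrun conjugate addition of the aryllithium: the ortho-acyloxy group accelerates exchange, the carbanion is held within bonding distance of the carbonyl carbon whereas the CH2 terminus is reachable only from the disfavoured E ester conformer, and the acrylate has no α-hydrogen that could quench the aryllithium. Regiochemistry is fixed by the C–Br bond, so the acyl group cannot go to C8.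

**Step 10**
Reactants: 16 rac-6-geranyl-3-[2-methoxy-4-(methoxymethoxy)phenyl]-7-(methoxymethoxy)-2,3-dihydro-4H-chromen-4-one
Product: 17 (3S,4S)-6-geranyl-3-[2-methoxy-4-(methoxymethoxy)phenyl]-7-(methoxymethoxy)-3,4-dihydro-2H-chromen-4-ol (cis)
Conditions: RuCl[(S,S)-TsDPEN](p-cymene) (2 mol %), HCO2H/Et3N (5:2), EtOAc, 40 °C
Reagents that add atoms: none
Why: Asymmetric transfer hydrogenation with dynamic kinetic resolution: C3 epimerises through the enol in the amine–formic acid medium while the (S,S)-configured ruthenium hydride reduces one ketone enantiomer anti to the C3 aryl group, so the cis-(3S,4S) alcohol should form, by analogy with the (S) carbinols this catalyst antipode gives from 4-chromanone-type aryl ketones.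

**Step 11**
Reactants: 17 (3S,4S)-6-geranyl-3-[2-methoxy-4-(methoxymethoxy)phenyl]-7-(methoxymethoxy)-3,4-dihydro-2H-chromen-4-ol
Product: 18 (3S)-6-geranyl-3-[2-methoxy-4-(methoxymethoxy)phenyl]-7-(methoxymethoxy)-2,3-dihydro-4H-chromen-4-one
Conditions: Dess–Martin periodinane (1.2 equiv), CH2Cl2, 0 °C to rt
Reagents that add atoms: none
Why: Dess–Martin oxidation of the benzylic alcohol under non-basic conditions should return the C4 ketone without touching the C3–H bond, so the S configuration from step 10 is kept.

**Step 12**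
Reactants: 18 (3S)-6-geranyl-3-[2-methoxy-4-(methoxymethoxy)phenyl]-7-(methoxymethoxy)-2,3-dihydro-4H-chromen-4-one
Product: 20 (3S)-6-geranyl-7-hydroxy-3-(4-hydroxy-2-methoxyphenyl)-2,3-dihydro-4H-chromen-4-one, via bis(dimethylborinate) 19 (not isolated)
Conditions: Me2BBr (2.5 equiv), CH2Cl2, −78 °C; then pH 7 phosphate buffer/THF, 0 °C
Reagents that add atoms: none
Why: Lewis-acid cleavage of both MOM acetals by Me2BBr at −78 °C (bromide attack on the boron-activated acetal) needs neither protic acid nor base, keeps O7 masked as a borinate until work-up so it cannot add to the geranyl alkene, and should leave the enolisable C3 centre and the aryl methyl ether intact.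

**Compound list**

1 | 4,6-dibromoresorcinol | Oc1cc(O)c(Br)cc1Br | starting material
2 | 2,4-dibromo-5-(triisopropylsilyloxy)phenol | CC(C)[Si](Oc1cc(O)c(Br)cc1Br)(C(C)C)C(C)C | intermediate
3 | [2,4-dibromo-5-(methoxymethoxy)phenoxy]triisopropylsilane | COCOc1cc(O[Si](C(C)C)(C(C)C)C(C)C)c(Br)cc1Br | intermediate
4 | geranyl bromide, (2E)-1-bromo-3,7-dimethylocta-2,6-diene | BrC/C=C(\C)CCC=C(C)C | starting material
5 | [5-bromo-2-(methoxymethoxy)-4-(triisopropylsilyloxy)phenyl]lithium (not isolated) | COCOc1cc(O[Si](C(C)C)(C(C)C)C(C)C)c(Br)cc1[Li] | intermediate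
6 | [2-bromo-4-geranyl-5-(methoxymethoxy)phenoxy]triisopropylsilane | COCOc1cc(O[Si](C(C)C)(C(C)C)C(C)C)c(Br)cc1C/C=C(\C)CCC=C(C)C | intermediate
7 | 2-bromo-4-geranyl-5-(methoxymethoxy)phenol | COCOc1cc(O)c(Br)cc1C/C=C(\C)CCC=C(C)C | intermediate
8 | 1-(4-hydroxy-2-methoxyphenyl)ethan-1-one | CC(=O)c1ccc(O)cc1OC | starting material
9 | 1-[2-methoxy-4-(methoxymethoxy)phenyl]ethan-1-one | CC(=O)c1ccc(OCOC)cc1OC | intermediate
10 | potassium 1-[2-methoxy-4-(methoxymethoxy)phenyl]ethen-1-olate (not isolated) | [K+].[O-]C(=C)c1ccc(OCOC)cc1OC | intermediate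
11 | 1-[2-methoxy-4-(methoxymethoxy)phenyl]ethenyl trifluoromethanesulfonate | C=C(OS(=O)(=O)C(F)(F)F)c1ccc(OCOC)cc1OC | intermediate
12 | 2-[2-methoxy-4-(methoxymethoxy)phenyl]prop-2-enoic acid | C=C(C(=O)O)c1ccc(OCOC)cc1OC | intermediate
13 | 2-bromo-4-geranyl-5-(methoxymethoxy)phenyl 2-[2-methoxy-4-(methoxymethoxy)phenyl]prop-2-enoate | C=C(C(=O)Oc1cc(OCOC)c(C/C=C(\C)CCC=C(C)C)cc1Br)c1ccc(OCOC)cc1OC | intermediate
14 | [5-geranyl-4-(methoxymethoxy)-2-({2-[2-methoxy-4-(methoxymethoxy)phenyl]prop-2-enoyl}oxy)phenyl]lithium (not isolated) | C=C(C(=O)Oc1cc(OCOC)c(C/C=C(\C)CCC=C(C)C)cc1[Li])c1ccc(OCOC)cc1OC | intermediate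
15 | 1-[5-geranyl-2-hydroxy-4-(methoxymethoxy)phenyl]-2-[2-methoxy-4-(methoxymethoxy)phenyl]prop-2-en-1-one (not isolated) | C=C(C(=O)c1cc(C/C=C(\C)CCC=C(C)C)c(OCOC)cc1O)c1ccc(OCOC)cc1OC | intermediate
16 | rac-6-geranyl-3-[2-methoxy-4-(methoxymethoxy)phenyl]-7-(methoxymethoxy)-2,3-dihydro-4H-chromen-4-one | COc1cc(OCOC)ccc1C1COc2cc(OCOC)c(C/C=C(\C)CCC=C(C)C)cc2C1=O | intermediate
17 | (3S,4S)-6-geranyl-3-[2-methoxy-4-(methoxymethoxy)phenyl]-7-(methoxymethoxy)-3,4-dihydro-2H-chromen-4-ol | COc1cc(OCOC)ccc1[C@H]1COc2cc(OCOC)c(C/C=C(\C)CCC=C(C)C)cc2[C@H]1O | intermediate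
18 | (3S)-6-geranyl-3-[2-methoxy-4-(methoxymethoxy)phenyl]-7-(methoxymethoxy)-2,3-dihydro-4H-chromen-4-one | COc1cc(OCOC)ccc1[C@H]1COc2cc(OCOC)c(C/C=C(\C)CCC=C(C)C)cc2C1=O | intermediate
19 | (3S)-7-(dimethylboranyloxy)-3-[4-(dimethylboranyloxy)-2-methoxyphenyl]-6-geranyl-2,3-dihydro-4H-chromen-4-one (not isolated) | COc1cc(OB(C)C)ccc1[C@H]1COc2cc(OB(C)C)c(C/C=C(\C)CCC=C(C)C)cc2C1=O | intermediate
20 | (3S)-6-geranyl-7-hydroxy-3-(4-hydroxy-2-methoxyphenyl)-2,3-dihydro-4H-chromen-4-one | COc1cc(O)ccc1[C@H]1COc2cc(O)c(C/C=C(\C)CCC=C(C)C)cc2C1=O | target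

**Step count and risks**

Total step count: 12. Longest linear sequence: 9 steps (1, 2, 3, 4, 8, 9, 10, 11, 12).

Steps most likely to fail:

1. Step 9 (proposed new method). t-BuLi may add to the aryl acrylate (carbolithiation or attack at the ester carbonyl) before it exchanges the bromide; the aryllithium may add in conjugate fashion instead of transferring the acyl group; or the vinyl ketone may oligomerise before ring closure. Fallback with known chemistry, from 7 back to 16: 7 would be O-alkylated with 3-bromo-N-methoxy-N-methylpropanamide (K2CO3, DMF) to 3-[2-bromo-4-geranyl-5-(methoxymethoxy)phenoxy]-N-methoxy-N-methylpropanamide F1. Bromine–lithium exchange (t-BuLi, THF, −78 °C) and Parham cyclization onto the amide would give 6-geranyl-7-(methoxymethoxy)chroman-4-one F2. α-Arylation of its enolate (Pd(OAc)2, P(t-Bu)3, NaOt-Bu, THF, 60 °C) with 1-bromo-2-methoxy-4-(methoxymethoxy)benzene F3, made from purchased 4-bromo-3-methoxyphenol and MOMCl, would give 16.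

2. Step 3. Exchange may occur at the bromine next to OTIPS and be followed by O-to-C silyl migration; both bromides may exchange; or the allyl bromide may be attacked at its tertiary end (SN2′) with loss of the linear E chain. Fallback, from 3 back to 7: the silyl ether would be removed first (n-Bu4NF, AcOH, THF) to give 2,4-dibromo-5-(methoxymethoxy)phenol F4. Deprotonation with NaH makes the phenoxide, which deactivates the bromide beside it and cannot undergo silyl migration, so n-BuLi at −78 °C should exchange only the bromide next to OMOM to give the C-lithiated sodium phenoxide F5. CuI-catalysed allylation with 4 would give 7 directly after work-up.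

3. Step 12. Lewis-acid-promoted enolisation at C3 would erode enantiopurity, and O7 may add to the neighbouring alkene of the geranyl chain during cleavage or work-up. Fallback, from 16 back to 20, which moves the acetal cleavage ahead of the stereo-setting step: 16 would be deprotected while still racemic (aq HCl, MeOH, rt) to rac-6-geranyl-7-hydroxy-3-(4-hydroxy-2-methoxyphenyl)chroman-4-one F6 and silylated (TIPSCl, imidazole, DMF) to the bis(triisopropylsilyl) ether F7. The same transfer hydrogenation as in step 10 would give the (3S,4S)-alcohol F8, Dess–Martin oxidation the (3S)-ketone F9, and buffered fluoride (n-Bu4NF, AcOH, THF, 0 °C) would release 20 without acid.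

**Further compounds**

F1 | step 9 | 3-[2-bromo-4-geranyl-5-(methoxymethoxy)phenoxy]-N-methoxy-N-methylpropanamide | CON(C)C(=O)CCOc1cc(OCOC)c(C/C=C(\C)CCC=C(C)C)cc1Br
F2 | step 9 | 6-geranyl-7-(methoxymethoxy)-2,3-dihydro-4H-chromen-4-one | COCOc1cc2OCCC(=O)c2cc1C/C=C(\C)CCC=C(C)C
F3 | step 9 | 1-bromo-2-methoxy-4-(methoxymethoxy)benzene | COCOc1ccc(Br)c(OC)c1
F4 | step 3 | 2,4-dibromo-5-(methoxymethoxy)phenol | COCOc1cc(O)c(Br)cc1Br
F5 | step 3 | sodium 2-bromo-4-lithio-5-(methoxymethoxy)phenolate | [Na+].[O-]c1cc(OCOC)c([Li])cc1Br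
F6 | step 12 | rac-6-geranyl-7-hydroxy-3-(4-hydroxy-2-methoxyphenyl)-2,3-dihydro-4H-chromen-4-one | COc1cc(O)ccc1C1COc2cc(O)c(C/C=C(\C)CCC=C(C)C)cc2C1=O
F7 | step 12 | rac-6-geranyl-3-[2-methoxy-4-(triisopropylsilyloxy)phenyl]-7-(triisopropylsilyloxy)-2,3-dihydro-4H-chromen-4-one | COc1cc(O[Si](C(C)C)(C(C)C)C(C)C)ccc1C1COc2cc(O[Si](C(C)C)(C(C)C)C(C)C)c(C/C=C(\C)CCC=C(C)C)cc2C1=O
F8 | step 12 | (3S,4S)-6-geranyl-3-[2-methoxy-4-(triisopropylsilyloxy)phenyl]-7-(triisopropylsilyloxy)-3,4-dihydro-2H-chromen-4-ol | COc1cc(O[Si](C(C)C)(C(C)C)C(C)C)ccc1[C@H]1COc2cc(O[Si](C(C)C)(C(C)C)C(C)C)c(C/C=C(\C)CCC=C(C)C)cc2[C@H]1O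
F9 | step 12 | (3S)-6-geranyl-3-[2-methoxy-4-(triisopropylsilyloxy)phenyl]-7-(triisopropylsilyloxy)-2,3-dihydro-4H-chromen-4-one | COc1cc(O[Si](C(C)C)(C(C)C)C(C)C)ccc1[C@H]1COc2cc(O[Si](C(C)C)(C(C)C)C(C)C)c(C/C=C(\C)CCC=C(C)C)cc2C1=O
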